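The runs come from a simulation for an exercise; noise was put on by code.

The constants I can use are two, both read from the epsilon run with its scatter. I suppose the stall there is partner's own clock running down, with substrate consumed in proportion to what is left.

| flask | substrate | partner | free catalyst | temperature | remark | time |
|---|---|---|---|---|---|---|
| epsilon | 38 mM | 49.4 mM | 3.8 mM | 80 °C | run made earlier |  |
| eta | 38 mM | 25 mM | 3.8 mM | 80 °C | run made earlier |  |
| oak | 38 mM (fed, over 5.0 h) | 49.4 mM | 3.8 mM | 80 °C | all else is in the flask from the start; the feed brings no volume worth counting | 25 h |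
| alder | 38 mM (in portions, 5, over 5.0 h) | 49.4 mM | 3.8 mM | 80 °C | first portion at the start, last at 5.0 h | 25 h |
| larch | 38 mM (fed, over 5.0 h) | 49.4 mM | 3.8 mM |  | the addition at 60 °C, then warmed to 80 °C; the feed brings no volume worth counting | 25 h |
| elm | 38 mM | 49.4 mM | 3.8 mM | 80 °C | everything together at the start | 25 h |

- epsilon (time / h: target / %, substrate / %): 1.33: 20, 81; 2.00: 28, 71; 3.00: 35, 61; 5.00: 40, 58; 10.0: 41, 60; 15.0: 37, 54
- eta (time / h: target / %, substrate / %): 0.333: 1, 101; 1.00: 10, 84; 2.00: 17, 78; 2.50: 23, 74; 4.00: 23, 76; 5.00: 23, 74

(readings scatter by 2 percentage points)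

- the earlier runs do not show what temperature does; that part of a forecast is a guess

* the best flask by amount of target, in percent of the substrate charged; "all alike" if 1.5 percentage points covers them all (oak / alder / larch / elm / all alike)
* amount of target at the end, in percent of the substrate charged, oak
* amount of target at the end, in percent of the substrate charged, alder
* amount of target at the end, in percent of the substrate charged, larch
* amount of target at the end, in percent of the substrate charged, elm

Then the reach, minus the logarithm of the unreacted share at the stall of 41%, is 0.528. The reading at 2.00 h gives a clock of 2.05 h. A portion added late sees only the rest of that clock. Averaged over a steady feed, the clock over the feed time, times one minus the exponential of minus feed time over clock, gives 0.375. I call this the feed factor, the mean share of the reach that fed substrate sees.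

Now the question turned round. For the flasks to come out alike, this factor must stand near one, with the clock long against the feed. But the clock is shorter than the feed of 5.0 h, so oak stands far from that. My reckoning gives 17.9% for oak and the epsilon stall for elm, and I set alder near oak. For larch the temperature effect is a guess, so I give no figure. A reversible stall fits both runs too; the clock is my choice.

The forecast says all alike, with 40% for oak, 40% for alder, 40% for larch and 40% for elm: “I favour equilibrium, with wide ranges”. My reckoning differs from it on oak.

The flasks give 23.8% for oak, 25.5% for alder, 40.8% for larch and 39.2% for elm, so the best is larch.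

    substrate + catalyst intermediate A → catalyst intermediate B (k = 120 M⁻¹ h⁻¹, Ea = 69.0 kJ mol⁻¹)
    partner → decomposed reagent (k = 0.610 h⁻¹, Ea = 107 kJ mol⁻¹)
    catalyst intermediate B ⇌ free catalyst + target (K = 0.0240 M, k = 9.50 h⁻¹, Ea = 99.0 kJ mol⁻¹, ΔH = −7.00 kJ mol⁻¹)
    partner + free catalyst ⇌ catalyst intermediate A (K = 380 M⁻¹, k = 270 M⁻¹ h⁻¹, Ea = 62.0 kJ mol⁻¹, ΔH = −25.0 kJ mol⁻¹)
    (constants at 80 °C)

In oak at 0.918 h, partner's half-life by decomposition is 1.1 h, shorter than the 4.9 h by its forward step onto free catalyst. At the end of the feed oak holds 1.25% of its partner, and larch holds 58.8%. Oak's reach over elm's is 0.546, more than my factor.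

For the repeat of oak at 105 °C, I shorten the clock by 107 kJ mol⁻¹ to 0.184 h and hold the reach. The factor becomes 0.0369, which gives 1.93% target. That flask gives 3.91%.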